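**Retrosynthetic overview**
1. Target 35 ← bis-silyl ether 34 ← copper-catalysed oxidative C–O coupling of (E)-alkenylboronate 32 with 3-methylbut-2-enoic acid 33 (key bond: the enol ester).
2. 32 ← alcohol 26 (oxidation, chromium boron-olefination with 30); the cis C7 acetonyl group of 26 ← tethered oxidative enol-ether coupling of isopropenyl ether 23 (new method).
3. Cycloheptenone 20 ← one-carbon ring expansion of cyclohexenyl silyl ether 12 with the zinc carbenoid from 17, which brings C2 and its CH2O arm.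
4. Side chain of 12 ← palladium-catalysed carbonylative B-alkyl Suzuki–Miyaura coupling of 7, CO and 8, then CBS reduction.
5. Ring order: the six-membered ring is made first by asymmetric Diels–Alder reaction of enal 3 with siloxydiene 5 (sets C5 and C6), then expanded to the only ring of the target.

Assumption: the boron Lewis acid in step 4 shows its usual facial sense for α-substituted enals (otherwise its mirror image is used); locants C1–C7 in the text are those of the target cycloheptenone (C1 = C=O, C2 bears CH2OH, C5 quaternary, C6 bears the enol ester, C7 bears the acetonyl group).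
Abbreviations in names: TBS = tert-butyl(dimethyl)silyl, PMB = 4-methoxybenzyl, TBSO and PMBO = the corresponding oxy groups.

**Step 1**
Reactants: 1 3-methylbut-2-en-1-ol
Product: 2 1-methoxy-4-{[(3-methylbut-2-en-1-yl)oxy]methyl}benzene
Conditions: NaH, 4-methoxybenzyl chloride, Bu4NI (cat.), THF–DMF, 0 °C to rt
Reagents that add atoms: 4-methoxybenzyl chloride, COc1ccc(CCl)cc1
Why: Williamson ether synthesis; the PMB ether masks the future C6 CH2OH arm and is later removable oxidatively beside silyl ethers.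

**Step 2**
Reactants: 2 1-methoxy-4-{[(3-methylbut-2-en-1-yl)oxy]methyl}benzene
Product: 3 (2E)-2-methyl-4-(PMBO)but-2-enal
Conditions: SeO2 (1.2 equiv), 1,4-dioxane, 80 °C
Reagents that add atoms: selenium dioxide, O=[Se]=O
Why: Riley allylic oxidation (ene reaction then 2,3-sigmatropic shift) selects the methyl group trans to the CH2O arm and runs on to the conjugated (E)-aldehyde.

**Step 3**
Reactants: 4 but-3-en-2-one
Product: 5 2-(TBSO)buta-1,3-diene
Conditions: TBSOTf, Et3N, Et2O, 0 °C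
Reagents that add atoms: tert-butyldimethylsilyl trifluoromethanesulfonate, CC(C)(C)[Si](C)(C)OS(=O)(=O)C(F)(F)F
Why: Soft enolisation and O-silylation of the methyl ketone give the electron-rich 2-siloxydiene.

**Step 4**
Reactants: 3 (2E)-2-methyl-4-(PMBO)but-2-enal; 5 2-(TBSO)buta-1,3-diene
Product: 6 (1S,6S)-1-methyl-6-[(PMBO)methyl]-4-(TBSO)cyclohex-3-ene-1-carbaldehyde
Conditions: (R)-o-tolyl oxazaborolidine activated with Tf2NH (20 mol %), CH2Cl2, −78 to −40 °C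
Reagents that add atoms: none
Why: Catalytic enantioselective Diels–Alder reaction: the CH2 terminus of the siloxydiene bonds to the aldehyde β-carbon (para orientation), the E geometry of 3 is transferred suprafacially so the methyl group and the CH2OPMB arm are cis, and the chiral boron Lewis acid shields one face of the s-trans enal so the diene adds to the Si face of C2 of 3, setting C5 and C6 of the target.

**Step 5**
Reactants: 6 (1S,6S)-1-methyl-6-[(PMBO)methyl]-4-(TBSO)cyclohex-3-ene-1-carbaldehyde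
Product: 7 (4R,5S)-4-ethenyl-4-methyl-5-[(PMBO)methyl]-1-(TBSO)cyclohex-1-ene
Conditions: Ph3PCH3Br, KOtBu, THF, 0 °C to rt
Reagents that add atoms: methyltriphenylphosphonium bromide, C[P+](c1ccccc1)(c1ccccc1)c1ccccc1.[Br-]
Why: Wittig methylenation of the non-enolisable quaternary aldehyde; no stereocentre is touched.

**Step 6**
Reactants: 7 (4R,5S)-4-ethenyl-4-methyl-5-[(PMBO)methyl]-1-(TBSO)cyclohex-1-ene; 8 2-bromoprop-1-ene
Product: 10 2-methyl-5-[(1S,6S)-1-methyl-6-[(PMBO)methyl]-4-(TBSO)cyclohex-3-en-1-yl]pent-1-en-3-one, via alkylborane 9 (not isolated)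
Conditions: 9-BBN, THF, 0 °C to rt; then Pd(PPh3)4 (5 mol %), K3PO4, CO (1 atm), 8, dioxane, 60 °C
Reagents that add atoms: carbon monoxide, [C-]#[O+]
Why: Anti-Markovnikov hydroboration of the vinyl group by 9-BBN (the trisubstituted silyl enol ether is left alone), then palladium-catalysed carbonylative B-alkyl Suzuki–Miyaura coupling (oxidative addition of 8, CO insertion, transmetalation, reductive elimination) joins side chain, CO and the isopropenyl unit.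

**Step 7**
Reactants: 10 2-methyl-5-[(1S,6S)-1-methyl-6-[(PMBO)methyl]-4-(TBSO)cyclohex-3-en-1-yl]pent-1-en-3-one
Product: 11 (3R)-2-methyl-5-[(1S,6S)-1-methyl-6-[(PMBO)methyl]-4-(TBSO)cyclohex-3-en-1-yl]pent-1-en-3-ol
Conditions: (S)-2-methyl-CBS-oxazaborolidine (20 mol %), catecholborane, toluene, −78 °C
Reagents that add atoms: none
Why: Corey–Bakshi–Shibata 1,2-reduction; the isopropenyl group acts as the large substituent, so the (S)-catalyst gives the (R)-allylic alcohol.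

**Step 8**
Reactants: 11 (3R)-2-methyl-5-[(1S,6S)-1-methyl-6-[(PMBO)methyl]-4-(TBSO)cyclohex-3-en-1-yl]pent-1-en-3-ol
Product: 12 (4S,5S)-4-methyl-4-[(3R)-4-methyl-3-(TBSO)pent-4-en-1-yl]-5-[(PMBO)methyl]-1-(TBSO)cyclohex-1-ene
Conditions: TBSCl, imidazole, DMF, rt
Reagents that add atoms: tert-butyl(chloro)dimethylsilane, CC(C)(C)[Si](C)(C)Cl
Why: Silylation protects the secondary allylic alcohol for the carbenoid, oxidation and enolate steps.

**Step 9**
Reactants: 13 ethane-1,2-diol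
Product: 14 2-(TBSO)ethan-1-ol
Conditions: NaH (1.0 equiv), THF, rt; then TBSCl, 0 °C to rt
Reagents that add atoms: tert-butyl(chloro)dimethylsilane, CC(C)(C)[Si](C)(C)Cl
Why: Monosilylation of the symmetrical diol through its sparingly soluble monosodium alkoxide.

**Step 10**
Reactants: 14 2-(TBSO)ethan-1-ol
Product: 15 (TBSO)acetaldehyde
Conditions: TEMPO (10 mol %), PhI(OAc)2, CH2Cl2, rt
Reagents that add atoms: none
Why: TEMPO-catalysed oxidation stops cleanly at the aldehyde.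

**Step 11**
Reactants: 15 (TBSO)acetaldehyde
Product: 16 (TBSO)acetaldehyde hydrazone
Conditions: N2H4·H2O (excess), EtOH, 0 °C to rt
Reagents that add atoms: hydrazine, NN
Why: Condensation to the hydrazone; excess hydrazine suppresses azine formation.

**Step 12**
Reactants: 16 (TBSO)acetaldehyde hydrazone
Product: 17 1,1-diiodo-2-(TBSO)ethane
Conditions: I2, Et3N, THF–Et2O, 0 °C
Reagents that add atoms: iodine, II
Why: Barton iodination: iodine oxidises the hydrazone to the diazo compound, which is captured by iodine with loss of N2 to give the geminal diiodide.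

**Step 13**
Reactants: 12 (4S,5S)-4-methyl-4-[(3R)-4-methyl-3-(TBSO)pent-4-en-1-yl]-5-[(PMBO)methyl]-1-(TBSO)cyclohex-1-ene; 17 1,1-diiodo-2-(TBSO)ethane
Product: 20 (5S,6S)-5-methyl-5-[(3R)-4-methyl-3-(TBSO)pent-4-en-1-yl]-6-[(PMBO)methyl]-2-[(TBSO)methyl]cyclohept-2-en-1-one, via siloxycyclopropane 18 (not isolated), via chloro ketone 19 (not isolated)
Conditions: Et2Zn, 17, CH2Cl2, 0 °C to rt; then FeCl3, DMF, 0 °C to rt; then NaOAc, MeOH, 60 °C
Reagents that add atoms: none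
Why: Furukawa-type Simmons–Smith cyclopropanation of the silyl enol ether by the substituted zinc carbenoid, then Ito–Saegusa ring expansion (one-electron oxidation by FeCl3 opens the internal cyclopropane bond, chlorine transfer gives the β-chloro ketone, acetate-induced E1cB loss of HCl) gives the cycloheptenone already carrying the C2 CH2OTBS arm; the cyclopropane stereocentres vanish and C5 and C6 are untouched.

**Step 14**
Reactants: 20 (5S,6S)-5-methyl-5-[(3R)-4-methyl-3-(TBSO)pent-4-en-1-yl]-6-[(PMBO)methyl]-2-[(TBSO)methyl]cyclohept-2-en-1-one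
Product: 21 (5S,6S)-6-(hydroxymethyl)-5-methyl-5-[(3R)-4-methyl-3-(TBSO)pent-4-en-1-yl]-2-[(TBSO)methyl]cyclohept-2-en-1-one
Conditions: DDQ, CH2Cl2–pH 7 buffer, 0 °C
Reagents that add atoms: none
Why: Oxidative PMB cleavage (benzylic hydride abstraction, hydrolysis) frees the primary alcohol while both silyl ethers stay.

**Step 15**
Reactants: 21 (5S,6S)-6-(hydroxymethyl)-5-methyl-5-[(3R)-4-methyl-3-(TBSO)pent-4-en-1-yl]-2-[(TBSO)methyl]cyclohept-2-en-1-one; 22 prop-1-en-2-yl acetate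
Product: 23 (5S,6S)-5-methyl-5-[(3R)-4-methyl-3-(TBSO)pent-4-en-1-yl]-6-[(prop-1-en-2-yloxy)methyl]-2-[(TBSO)methyl]cyclohept-2-en-1-one
Conditions: [Ir(cod)Cl]2 (2 mol %), Na2CO3, toluene, 100 °C
Reagents that add atoms: none
Why: Iridium-catalysed transfer vinylation (alkoxide addition to the enol acetate, β-acetate elimination) turns the alcohol into the isopropenyl ether that serves as a tethered acetone enol equivalent.

**Step 16**
Reactants: 23 (5S,6S)-5-methyl-5-[(3R)-4-methyl-3-(TBSO)pent-4-en-1-yl]-6-[(prop-1-en-2-yloxy)methyl]-2-[(TBSO)methyl]cyclohept-2-en-1-one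
Product: 26 (5S,6S,7R)-6-(hydroxymethyl)-5-methyl-5-[(3R)-4-methyl-3-(TBSO)pent-4-en-1-yl]-7-(2-oxopropyl)-2-[(TBSO)methyl]cyclohept-2-en-1-one, via silyl dienol ether 24 (not isolated), via cyclic hemiketal 25 (not isolated)
Conditions: LiN(SiMe3)2, Me3SiCl, THF, −78 °C; then (NH4)2Ce(NO3)6 (2.2 equiv), NaHCO3, MeCN, −30 °C; aq. NaHCO3 work-up
Reagents that add atoms: water, O
Why: Proposed new method: temporary-tether oxidative enol-ether coupling – tetravalent cerium oxidises the kinetic silyl dienol ether 24 to the planar C7 α-keto radical, which can add only along its π axis to the CH2 terminus of the isopropenyl ether held on the neighbouring C6 arm (6-endo closure to a cis-fused oxabicycle); the α-alkoxy radical is oxidised to the oxocarbenium ion, water gives hemiketal 25, and this opens to the methyl ketone and the free CH2OH, so the acetonyl group arrives cis to the C6 arm (7R); the closest known reactions are the intermolecular (NH4)2Ce(NO3)6-mediated coupling of silyl enol ethers with simple enol ethers to 1,4-dicarbonyl compounds and silicon-tethered oxidative enolate couplings.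

**Step 17**
Reactants: 27 dichloromethane
Product: 28 (dichloromethyl)boronic acid
Conditions: n-BuLi, THF, −100 °C; B(OMe)3; then aq. HCl
Reagents that add atoms: trimethyl borate, COB(OC)OC; water, O
Why: Deprotonation of dichloromethane and borylation of LiCHCl2 (Matteson-type chemistry), then hydrolysis of the borate.

**Step 18**
Reactants: 28 (dichloromethyl)boronic acid; 29 2,3-dimethylbutane-2,3-diol
Product: 30 2-(dichloromethyl)-4,4,5,5-tetramethyl-1,3,2-dioxaborolane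
Conditions: MgSO4, CH2Cl2, rt
Reagents that add atoms: none
Why: Esterification of the boronic acid with pinacol under dehydrating conditions.

**Step 19**
Reactants: 26 (5S,6S,7R)-6-(hydroxymethyl)-5-methyl-5-[(3R)-4-methyl-3-(TBSO)pent-4-en-1-yl]-7-(2-oxopropyl)-2-[(TBSO)methyl]cyclohept-2-en-1-one; 30 2-(dichloromethyl)-4,4,5,5-tetramethyl-1,3,2-dioxaborolane
Product: 32 (5S,6S,7R)-5-methyl-5-[(3R)-4-methyl-3-(TBSO)pent-4-en-1-yl]-7-(2-oxopropyl)-6-[(E)-2-(4,4,5,5-tetramethyl-1,3,2-dioxaborolan-2-yl)ethenyl]-2-[(TBSO)methyl]cyclohept-2-en-1-one, via aldehyde 31 (not isolated)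
Conditions: Dess–Martin periodinane, NaHCO3, CH2Cl2, 0 °C; filtration; then CrCl2, LiI, 30, THF, rt
Reagents that add atoms: none
Why: Dess–Martin oxidation and, without isolating the epimerisable aldehyde, Takai–Utimoto-type chromium olefination with the geminal dichromium species from 30, which attacks only the aldehyde and gives the (E)-alkenylboronate by anti-periplanar elimination.

**Step 20**
Reactants: 32 (5S,6S,7R)-5-methyl-5-[(3R)-4-methyl-3-(TBSO)pent-4-en-1-yl]-7-(2-oxopropyl)-6-[(E)-2-(4,4,5,5-tetramethyl-1,3,2-dioxaborolan-2-yl)ethenyl]-2-[(TBSO)methyl]cyclohept-2-en-1-one; 33 3-methylbut-2-enoic acid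
Product: 34 (E)-2-{(1S,2S,7R)-2-methyl-2-[(3R)-4-methyl-3-(TBSO)pent-4-en-1-yl]-6-oxo-7-(2-oxopropyl)-5-[(TBSO)methyl]cyclohept-4-en-1-yl}ethenyl 3-methylbut-2-enoate
Conditions: Cu(OAc)2 (30 mol %), Et3N, 4 Å MS, O2 (1 atm), CH2Cl2–MeCN, rt
Reagents that add atoms: none
Why: Copper-catalysed oxidative Chan–Lam-type C–O coupling: the alkenyl group passes from boron to the divalent copper carboxylate, oxidation to trivalent copper and reductive elimination form the enol ester with retention of the E geometry.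

**Step 21**
Reactants: 34 (E)-2-{(1S,2S,7R)-2-methyl-2-[(3R)-4-methyl-3-(TBSO)pent-4-en-1-yl]-6-oxo-7-(2-oxopropyl)-5-[(TBSO)methyl]cyclohept-4-en-1-yl}ethenyl 3-methylbut-2-enoate
Product: 35 (E)-2-{(1S,2S,7R)-2-[(3R)-3-hydroxy-4-methylpent-4-en-1-yl]-5-(hydroxymethyl)-2-methyl-6-oxo-7-(2-oxopropyl)cyclohept-4-en-1-yl}ethenyl 3-methylbut-2-enoate
Conditions: HF·pyridine, pyridine, THF, 0 °C to rt
Reagents that add atoms: none
Why: Buffered fluoride desilylation removes both TBS groups; the enol ester, the enone and the epimerisable C7 centre tolerate these mildly acidic conditions.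

**Compound list**
1 | 3-methylbut-2-en-1-ol | CC(C)=CCO | starting material
2 | 1-methoxy-4-{[(3-methylbut-2-en-1-yl)oxy]methyl}benzene | CC(C)=CCOCc1ccc(OC)cc1 | intermediate
3 | (2E)-2-methyl-4-(PMBO)but-2-enal | O=C/C(C)=C/COCc1ccc(OC)cc1 | intermediate
4 | but-3-en-2-one | CC(=O)C=C | starting material
5 | 2-(TBSO)buta-1,3-diene | C=CC(=C)O[Si](C)(C)C(C)(C)C | intermediate
6 | (1S,6S)-1-methyl-6-[(PMBO)methyl]-4-(TBSO)cyclohex-3-ene-1-carbaldehyde | O=C[C@@]1(C)CC=C(O[Si](C)(C)C(C)(C)C)C[C@@H]1COCc2ccc(OC)cc2 | intermediate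
7 | (4R,5S)-4-ethenyl-4-methyl-5-[(PMBO)methyl]-1-(TBSO)cyclohex-1-ene | C=C[C@@]1(C)CC=C(O[Si](C)(C)C(C)(C)C)C[C@@H]1COCc2ccc(OC)cc2 | intermediate
8 | 2-bromoprop-1-ene | CC(Br)=C | starting material
9 | 9-{2-[(1S,6S)-1-methyl-6-[(PMBO)methyl]-4-(TBSO)cyclohex-3-en-1-yl]ethyl}-9-borabicyclo[3.3.1]nonane | B1(CC[C@@]2(C)CC=C(O[Si](C)(C)C(C)(C)C)C[C@@H]2COCc3ccc(OC)cc3)C4CCCC1CCC4 | intermediate
10 | 2-methyl-5-[(1S,6S)-1-methyl-6-[(PMBO)methyl]-4-(TBSO)cyclohex-3-en-1-yl]pent-1-en-3-one | C=C(C)C(=O)CC[C@@]1(C)CC=C(O[Si](C)(C)C(C)(C)C)C[C@@H]1COCc2ccc(OC)cc2 | intermediate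
11 | (3R)-2-methyl-5-[(1S,6S)-1-methyl-6-[(PMBO)methyl]-4-(TBSO)cyclohex-3-en-1-yl]pent-1-en-3-ol | C=C(C)[C@H](O)CC[C@@]1(C)CC=C(O[Si](C)(C)C(C)(C)C)C[C@@H]1COCc2ccc(OC)cc2 | intermediate
12 | (4S,5S)-4-methyl-4-[(3R)-4-methyl-3-(TBSO)pent-4-en-1-yl]-5-[(PMBO)methyl]-1-(TBSO)cyclohex-1-ene | C=C(C)[C@H](O[Si](C)(C)C(C)(C)C)CC[C@@]1(C)CC=C(O[Si](C)(C)C(C)(C)C)C[C@@H]1COCc2ccc(OC)cc2 | intermediate
13 | ethane-1,2-diol | OCCO | starting material
14 | 2-(TBSO)ethan-1-ol | OCCO[Si](C)(C)C(C)(C)C | intermediate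
15 | (TBSO)acetaldehyde | O=CCO[Si](C)(C)C(C)(C)C | intermediate
16 | (TBSO)acetaldehyde hydrazone | NN=CCO[Si](C)(C)C(C)(C)C | intermediate
17 | 1,1-diiodo-2-(TBSO)ethane | IC(I)CO[Si](C)(C)C(C)(C)C | intermediate
18 | (3S,4S)-4-methyl-4-[(3R)-4-methyl-3-(TBSO)pent-4-en-1-yl]-3-[(PMBO)methyl]-1-(TBSO)-7-[(TBSO)methyl]bicyclo[4.1.0]heptane (mixture at C1, C6 and C7) | C=C(C)[C@H](O[Si](C)(C)C(C)(C)C)CC[C@@]1(C)CC2C(CO[Si](C)(C)C(C)(C)C)C2(O[Si](C)(C)C(C)(C)C)C[C@@H]1COCc3ccc(OC)cc3 | intermediate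
19 | (5S,6S)-3-chloro-5-methyl-5-[(3R)-4-methyl-3-(TBSO)pent-4-en-1-yl]-6-[(PMBO)methyl]-2-[(TBSO)methyl]cycloheptan-1-one (mixture at C2 and C3) | C=C(C)[C@H](O[Si](C)(C)C(C)(C)C)CC[C@@]1(C)CC(Cl)C(CO[Si](C)(C)C(C)(C)C)C(=O)C[C@@H]1COCc2ccc(OC)cc2 | intermediate
20 | (5S,6S)-5-methyl-5-[(3R)-4-methyl-3-(TBSO)pent-4-en-1-yl]-6-[(PMBO)methyl]-2-[(TBSO)methyl]cyclohept-2-en-1-one | C=C(C)[C@H](O[Si](C)(C)C(C)(C)C)CC[C@@]1(C)CC=C(CO[Si](C)(C)C(C)(C)C)C(=O)C[C@@H]1COCc2ccc(OC)cc2 | intermediate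
21 | (5S,6S)-6-(hydroxymethyl)-5-methyl-5-[(3R)-4-methyl-3-(TBSO)pent-4-en-1-yl]-2-[(TBSO)methyl]cyclohept-2-en-1-one | C=C(C)[C@H](O[Si](C)(C)C(C)(C)C)CC[C@@]1(C)CC=C(CO[Si](C)(C)C(C)(C)C)C(=O)C[C@@H]1CO | intermediate
22 | prop-1-en-2-yl acetate | CC(=C)OC(C)=O | starting material
23 | (5S,6S)-5-methyl-5-[(3R)-4-methyl-3-(TBSO)pent-4-en-1-yl]-6-[(prop-1-en-2-yloxy)methyl]-2-[(TBSO)methyl]cyclohept-2-en-1-one | C=C(C)[C@H](O[Si](C)(C)C(C)(C)C)CC[C@@]1(C)CC=C(CO[Si](C)(C)C(C)(C)C)C(=O)C[C@@H]1COC(C)=C | intermediate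
24 | (3S,4S)-4-methyl-4-[(3R)-4-methyl-3-(TBSO)pent-4-en-1-yl]-3-[(prop-1-en-2-yloxy)methyl]-7-[(TBSO)methyl]-1-(trimethylsilyloxy)cyclohepta-1,6-diene | C=C(C)[C@H](O[Si](C)(C)C(C)(C)C)CC[C@@]1(C)CC=C(CO[Si](C)(C)C(C)(C)C)C(O[Si](C)(C)C)=C[C@@H]1COC(C)=C | intermediate
25 | cis-fused cyclic hemiketal of 26 (oxygen of the C6 CH2O arm bonded to the side-chain ketone carbon; 2-hydroxy-2-methyltetrahydropyran fused at C6–C7) | C=C(C)[C@H](O[Si](C)(C)C(C)(C)C)CC[C@@]1(C)CC=C(CO[Si](C)(C)C(C)(C)C)C(=O)[C@@H]2CC(C)(O)OC[C@H]12 | intermediate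
26 | (5S,6S,7R)-6-(hydroxymethyl)-5-methyl-5-[(3R)-4-methyl-3-(TBSO)pent-4-en-1-yl]-7-(2-oxopropyl)-2-[(TBSO)methyl]cyclohept-2-en-1-one | C=C(C)[C@H](O[Si](C)(C)C(C)(C)C)CC[C@@]1(C)CC=C(CO[Si](C)(C)C(C)(C)C)C(=O)[C@H](CC(C)=O)[C@@H]1CO | intermediate
27 | dichloromethane | ClCCl | starting material
28 | (dichloromethyl)boronic acid | OB(O)C(Cl)Cl | intermediate
29 | 2,3-dimethylbutane-2,3-diol | CC(C)(O)C(C)(C)O | starting material
30 | 2-(dichloromethyl)-4,4,5,5-tetramethyl-1,3,2-dioxaborolane | ClC(Cl)B1OC(C)(C)C(C)(C)O1 | intermediate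
31 | (1S,2S,7R)-2-methyl-2-[(3R)-4-methyl-3-(TBSO)pent-4-en-1-yl]-6-oxo-7-(2-oxopropyl)-5-[(TBSO)methyl]cyclohept-4-ene-1-carbaldehyde | C=C(C)[C@H](O[Si](C)(C)C(C)(C)C)CC[C@@]1(C)CC=C(CO[Si](C)(C)C(C)(C)C)C(=O)[C@H](CC(C)=O)[C@@H]1C=O | intermediate
32 | (5S,6S,7R)-5-methyl-5-[(3R)-4-methyl-3-(TBSO)pent-4-en-1-yl]-7-(2-oxopropyl)-6-[(E)-2-(4,4,5,5-tetramethyl-1,3,2-dioxaborolan-2-yl)ethenyl]-2-[(TBSO)methyl]cyclohept-2-en-1-one | C=C(C)[C@H](O[Si](C)(C)C(C)(C)C)CC[C@@]1(C)CC=C(CO[Si](C)(C)C(C)(C)C)C(=O)[C@H](CC(C)=O)[C@@H]1/C=C/B2OC(C)(C)C(C)(C)O2 | intermediate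
33 | 3-methylbut-2-enoic acid | CC(C)=CC(=O)O | starting material
34 | (E)-2-{(1S,2S,7R)-2-methyl-2-[(3R)-4-methyl-3-(TBSO)pent-4-en-1-yl]-6-oxo-7-(2-oxopropyl)-5-[(TBSO)methyl]cyclohept-4-en-1-yl}ethenyl 3-methylbut-2-enoate | C=C(C)[C@H](O[Si](C)(C)C(C)(C)C)CC[C@@]1(C)CC=C(CO[Si](C)(C)C(C)(C)C)C(=O)[C@H](CC(C)=O)[C@@H]1/C=C/OC(=O)C=C(C)C | intermediate
35 | (E)-2-{(1S,2S,7R)-2-[(3R)-3-hydroxy-4-methylpent-4-en-1-yl]-5-(hydroxymethyl)-2-methyl-6-oxo-7-(2-oxopropyl)cyclohept-4-en-1-yl}ethenyl 3-methylbut-2-enoate | C=C(C)[C@H](O)CC[C@@]1(C)CC=C(CO)C(=O)[C@H](CC(C)=O)[C@@H]1/C=C/OC(=O)C=C(C)C | target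

**Step count**
Total: 21 steps. Longest linear sequence: 14 steps (1, 2, 4, 5, 6, 7, 8, 13, 14, 15, 16, 19, 20, 21).

**Three steps most likely to fail**

Step 16 (the new tethered oxidative coupling). Risks are intermolecular dimerisation of the radical, 5-exo closure, or loss of the enol ether before coupling. The fallback uses known chemistry, sets out from 21 and comes back at 26. Alcohol 21 is silylated (Et3SiCl, imidazole) to (5S,6S)-5-methyl-5-[(3R)-4-methyl-3-(TBSO)pent-4-en-1-yl]-2-[(TBSO)methyl]-6-[(triethylsilyloxy)methyl]cyclohept-2-en-1-one F1. Its kinetic lithium enolate (LiN(SiMe3)2, THF, −78 °C) adds to 2,2-dimethoxypropanal to give the aldol adduct (5S,6S)-7-(1-hydroxy-2,2-dimethoxypropyl) ketone F2. Mesylation and elimination (MsCl, Et3N, then DBU) give the (5S,6R,7E)-7-(2,2-dimethoxypropylidene) ketone F3. PPTS in wet acetone removes the ketal and the triethylsilyl group to give the (5S,6R,7E)-6-(hydroxymethyl)-7-(2-oxopropylidene) ene-dione F4. Hantzsch ester on silica gel (or Zn, AcOH) reduces the doubly activated exocyclic alkene chemoselectively; protonation at C7 anti to the pseudo-axial C6 arm gives 26. Stereocontrol here is kinetic and likely lower than in the tethered step.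

Step 13 (substituted zinc carbenoid and ring expansion). The β-silyloxy carbenoid may eliminate, or the oxidative opening may cleave the wrong cyclopropane bond. The fallback sets out from 12 and comes back at 20. Et2Zn and CH2I2 give the parent siloxycyclopropane (3S,4S)-4-methyl-4-[(3R)-4-methyl-3-(TBSO)pent-4-en-1-yl]-3-[(PMBO)methyl]-1-(TBSO)bicyclo[4.1.0]heptane F5. FeCl3 in DMF gives the 3-chloro ketone (5S,6S)-3-chloro-5-methyl-5-[(3R)-4-methyl-3-(TBSO)pent-4-en-1-yl]-6-[(PMBO)methyl]cycloheptan-1-one F6, and NaOAc in MeOH gives the cycloheptenone (5S,6S)-5-methyl-5-[(3R)-4-methyl-3-(TBSO)pent-4-en-1-yl]-6-[(PMBO)methyl]cyclohept-2-en-1-one F7. A Morita–Baylis–Hillman reaction with aqueous formaldehyde (imidazole, THF–H2O) installs the C2 arm as the (5S,6S)-2-(hydroxymethyl) enone F8, and TBSCl with imidazole gives 20.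

Step 6 (carbonylative coupling). Direct non-carbonylative coupling or polymerisation of the isopropenyl ketone may compete. The fallback sets out from 7 and comes back at 11. Hydroboration with Et2BH gives diethyl{2-[(1S,6S)-1-methyl-6-[(PMBO)methyl]-4-(TBSO)cyclohex-3-en-1-yl]ethyl}borane F9. Boron–zinc exchange with Et2Zn gives bis{2-[(1R,6S)-1-methyl-6-[(PMBO)methyl]-4-(TBSO)cyclohex-3-en-1-yl]ethyl}zinc F10. Addition to 2-methylprop-2-enal catalysed by Ti(OiPr)4 and (1S,2S)-N,N′-bis(trifluoromethylsulfonyl)cyclohexane-1,2-diamine then gives allylic alcohol 11 directly, so step 7 is skipped.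

**Further compounds**
F1 | step 16 | (5S,6S)-5-methyl-5-[(3R)-4-methyl-3-(TBSO)pent-4-en-1-yl]-2-[(TBSO)methyl]-6-[(triethylsilyloxy)methyl]cyclohept-2-en-1-one | C=C(C)[C@H](O[Si](C)(C)C(C)(C)C)CC[C@@]1(C)CC=C(CO[Si](C)(C)C(C)(C)C)C(=O)C[C@@H]1CO[Si](CC)(CC)CC
F2 | step 16 | (5S,6S)-7-(1-hydroxy-2,2-dimethoxypropyl)-5-methyl-5-[(3R)-4-methyl-3-(TBSO)pent-4-en-1-yl]-2-[(TBSO)methyl]-6-[(triethylsilyloxy)methyl]cyclohept-2-en-1-one (mixture at C7 and the carbinol carbon) | C=C(C)[C@H](O[Si](C)(C)C(C)(C)C)CC[C@@]1(C)CC=C(CO[Si](C)(C)C(C)(C)C)C(=O)C(C(O)C(C)(OC)OC)[C@@H]1CO[Si](CC)(CC)CC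
F3 | step 16 | (5S,6R,7E)-7-(2,2-dimethoxypropylidene)-5-methyl-5-[(3R)-4-methyl-3-(TBSO)pent-4-en-1-yl]-2-[(TBSO)methyl]-6-[(triethylsilyloxy)methyl]cyclohept-2-en-1-one | C=C(C)[C@H](O[Si](C)(C)C(C)(C)C)CC[C@@]1(C)CC=C(CO[Si](C)(C)C(C)(C)C)C(=O)/C(=C/C(C)(OC)OC)[C@@H]1CO[Si](CC)(CC)CC
F4 | step 16 | (5S,6R,7E)-6-(hydroxymethyl)-5-methyl-5-[(3R)-4-methyl-3-(TBSO)pent-4-en-1-yl]-7-(2-oxopropylidene)-2-[(TBSO)methyl]cyclohept-2-en-1-one | C=C(C)[C@H](O[Si](C)(C)C(C)(C)C)CC[C@@]1(C)CC=C(CO[Si](C)(C)C(C)(C)C)C(=O)/C(=C/C(C)=O)[C@@H]1CO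
F5 | step 13 | (3S,4S)-4-methyl-4-[(3R)-4-methyl-3-(TBSO)pent-4-en-1-yl]-3-[(PMBO)methyl]-1-(TBSO)bicyclo[4.1.0]heptane | C=C(C)[C@H](O[Si](C)(C)C(C)(C)C)CC[C@@]1(C)CC2CC2(O[Si](C)(C)C(C)(C)C)C[C@@H]1COCc3ccc(OC)cc3
F6 | step 13 | (5S,6S)-3-chloro-5-methyl-5-[(3R)-4-methyl-3-(TBSO)pent-4-en-1-yl]-6-[(PMBO)methyl]cycloheptan-1-one | C=C(C)[C@H](O[Si](C)(C)C(C)(C)C)CC[C@@]1(C)CC(Cl)CC(=O)C[C@@H]1COCc2ccc(OC)cc2
F7 | step 13 | (5S,6S)-5-methyl-5-[(3R)-4-methyl-3-(TBSO)pent-4-en-1-yl]-6-[(PMBO)methyl]cyclohept-2-en-1-one | C=C(C)[C@H](O[Si](C)(C)C(C)(C)C)CC[C@@]1(C)CC=CC(=O)C[C@@H]1COCc2ccc(OC)cc2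
F8 | step 13 | (5S,6S)-2-(hydroxymethyl)-5-methyl-5-[(3R)-4-methyl-3-(TBSO)pent-4-en-1-yl]-6-[(PMBO)methyl]cyclohept-2-en-1-one | C=C(C)[C@H](O[Si](C)(C)C(C)(C)C)CC[C@@]1(C)CC=C(CO)C(=O)C[C@@H]1COCc2ccc(OC)cc2
F9 | step 6 | diethyl{2-[(1S,6S)-1-methyl-6-[(PMBO)methyl]-4-(TBSO)cyclohex-3-en-1-yl]ethyl}borane | CCB(CC)CC[C@@]1(C)CC=C(O[Si](C)(C)C(C)(C)C)C[C@@H]1COCc2ccc(OC)cc2
F10 | step 6 | bis{2-[(1R,6S)-1-methyl-6-[(PMBO)methyl]-4-(TBSO)cyclohex-3-en-1-yl]ethyl}zinc | C(C[C@@]1(C)CC=C(O[Si](C)(C)C(C)(C)C)C[C@@H]1COCc2ccc(OC)cc2)[Zn]CC[C@@]3(C)CC=C(O[Si](C)(C)C(C)(C)C)C[C@@H]3COCc4ccc(OC)cc4
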